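**Retrosynthetic overview**
1. The target is a 2-hydroxychroman-4-one. It is unmasked last by hydrogenolysis of three benzyl ethers, fluoride cleavage of the C2–O and Cα–O silyl groups, and oxidation of a C4 methylene to the ketone.
2. Ring C and the bonds C4–C3 and O1–C2 come from a hetero-Diels–Alder reaction of an ortho-quinone methide (O1=C8a–C4a=C4) with an (S,E)-γ-silyloxy silyl enol ether.
3. The strategy rests on ring A, a hexasubstituted benzene in which O1 (on C8a) is para to the C6 methoxy oxygen and C4a carries the one-carbon unit C4. This is the pattern produced by 4π opening and 6π closure of a 4-allenyl-4-methoxycyclobutenone. The squarate supplies C8–Me, C7–O, C6–OMe and O1; the alkoxyallene supplies C5–O, C4a and C4.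
4. The enol ether takes its E geometry from (E)-3-silyloxyacrolein and its Cα configuration from a catalytic asymmetric aryl transfer. Ring B arrives intact with the aryl bromide.
5. Order of ring formation: ring B is present from the start; ring A and then ring C are closed in one operation.

Key step: step 10

Remark on the chemistry: in the free target C2 is a lactol carbon and C3 lies between the C4 ketone and the masked C2 aldehyde, so both can equilibrate by ring–chain tautomerism. It is assumed that the drawn 2,3-trans isomer with (S)-Cα is the preferred one. Cα is therefore the centre that must be fixed irreversibly. Base-mediated correction at C3 is avoided throughout, because 2-oxygenated chroman-4-ones eliminate to chromones under base.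

**Route**

Step 1
Reactants: 1 squaric acid
Product: 2 dibenzyl squarate [3,4-bis(benzyloxy)cyclobut-3-ene-1,2-dione]
Conditions: BnOH (excess), PhMe, reflux, Dean–Stark
Reagents that add atoms: benzyl alcohol, OCc1ccccc1
Why: Squaric acid is a strong vinylogous diacid and should esterify under azeotropic removal of water (Fischer-type esterification) without added catalyst.

Step 2
Reactants: 2 dibenzyl squarate
Product: 3 2,3-bis(benzyloxy)-4-hydroxy-4-methylcyclobut-2-en-1-one (racemic)
Conditions: MeLi, THF, −78 °C; aq. NH4Cl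
Reagents that add atoms: methyllithium, [Li]C
Why: Organolithium 1,2-addition to one of the two equivalent carbonyl groups of a squarate diester should stop at the mono-adduct at −78 °C.

Step 3
Reactants: 3 2,3-bis(benzyloxy)-4-hydroxy-4-methylcyclobut-2-en-1-one
Product: 4 3-(benzyloxy)-4-methylcyclobut-3-ene-1,2-dione
Conditions: conc. HCl (cat.), CH2Cl2, rt
Reagents that add atoms: none
Why: Acid ionises the tertiary carbinol to a benzyloxy-stabilised cyclobutenyl cation, water returns at C2 and benzyl alcohol is expelled, which is the standard acid-mediated rearrangement of squarate adducts to 3-alkoxy-4-alkylcyclobutenediones.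

Step 4
Reactants: 5 benzyl propargyl ether
Product: 6 benzyloxyallene [(propa-1,2-dienyloxy)methylbenzene]
Conditions: KOt-Bu (0.3 equiv), THF, rt
Reagents that add atoms: none
Why: Base-catalysed prototropic propargyl-to-allenyl ether isomerisation should stop at the alkoxyallene under these mild conditions.

Step 5
Reactants: 6 benzyloxyallene, 4 3-(benzyloxy)-4-methylcyclobut-3-ene-1,2-dione
Product: 9 3-(benzyloxy)-4-[1-(benzyloxy)propa-1,2-dienyl]-4-methoxy-2-methylcyclobut-2-en-1-one (racemic), via 1-(benzyloxy)-1-lithiopropa-1,2-diene 7 (not isolated), via lithium cyclobutenolate 8 (not isolated)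
Conditions: n-BuLi, THF, −78 to −40 °C; then 4, −78 °C; then MeOTf, −78 to 0 °C
Reagents that add atoms: methyl trifluoromethanesulfonate, COS(=O)(=O)C(F)(F)F
Why: The alkoxyallene is lithiated at its oxygen-bearing carbon and adds 1,2 to the more electrophilic carbonyl of 4 (the one next to the benzyloxy-bearing carbon, the other being deactivated as a vinylogous ester), and the lithium alkoxide is then O-methylated (Williamson-type etherification); this regiochemistry fixes the ring A substitution pattern.

Step 6
Reactants: 10 1,1,3,3-tetramethoxypropane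
Product: 11 sodium (E)-3-oxoprop-1-en-1-olate (sodium malonaldehyde)
Conditions: 1 M HCl (cat.), H2O, 40 °C; then NaOH (1 equiv), 0 °C; evaporate, triturate with acetone
Reagents that add atoms: sodium hydroxide, [Na+].[OH-]; water, O
Why: Acid-catalysed acetal hydrolysis liberates malonaldehyde, a vinylogous carboxylic acid that is isolated as its stable sodium enolate.

Step 7
Reactants: 11 sodium (E)-3-oxoprop-1-en-1-olate
Product: 12 (E)-3-[(tert-butyldimethylsilyl)oxy]prop-2-enal
Conditions: TBSCl, DMF, 0 °C to rt
Reagents that add atoms: tert-butyldimethylsilyl chloride, CC(C)(C)[Si](C)(C)Cl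
Why: O-Silylation of the delocalised enolate should give the push–pull enal as its thermodynamically preferred E isomer.

Step 8
Reactants: 13 1-(benzyloxy)-4-bromobenzene, 12 (E)-3-[(tert-butyldimethylsilyl)oxy]prop-2-enal
Product: 17 (S,E)-1-[4-(benzyloxy)phenyl]-3-[(tert-butyldimethylsilyl)oxy]prop-2-en-1-ol, via 4-(benzyloxy)phenyllithium 14 (not isolated), via [4-(benzyloxy)phenyl]zinc chloride 15 (not isolated), via [4-(benzyloxy)phenyl](butyl)zinc 16 (not isolated)
Conditions: n-BuLi, t-BuOMe, −78 °C; ZnCl2; n-BuLi; N,N,N′,N′-tetraethylethylenediamine; (+)-3-exo-morpholinoisoborneol (5 mol%), PhMe; then 12, 0 °C; aq. NaHCO3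
Reagents that add atoms: none
Why: This is an amino-alcohol-catalysed enantioselective 1,2-addition of an arylzinc to an aldehyde, with the diamine sequestering LiCl to suppress the racemic background; the ligand enantiomer is chosen for aryl delivery to the Re face, which should give (S) at Cα, and the E geometry is carried over unchanged from 12.

Step 9
Reactants: 17 (S,E)-1-[4-(benzyloxy)phenyl]-3-[(tert-butyldimethylsilyl)oxy]prop-2-en-1-ol
Product: 18 (S,E)-3-[4-(benzyloxy)phenyl]-1,3-bis[(tert-butyldimethylsilyl)oxy]prop-1-ene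
Conditions: TBSCl, imidazole, DMF, rt; chromatography on Et3N-treated silica
Reagents that add atoms: tert-butyldimethylsilyl chloride, CC(C)(C)[Si](C)(C)Cl
Why: Silylation of a secondary benzylic alcohol under basic, non-ionising conditions should leave the silyl enol ether and the Cα configuration intact.

Step 10
Reactants: 9 3-(benzyloxy)-4-[1-(benzyloxy)propa-1,2-dienyl]-4-methoxy-2-methylcyclobut-2-en-1-one, 18 (S,E)-3-[4-(benzyloxy)phenyl]-1,3-bis[(tert-butyldimethylsilyl)oxy]prop-1-ene
Product: 21 (2R,3R)-5,7-bis(benzyloxy)-3-{(S)-[4-(benzyloxy)phenyl][(tert-butyldimethylsilyl)oxy]methyl}-2-[(tert-butyldimethylsilyl)oxy]-6-methoxy-8-methylchromane, via dienylketene 19 (not isolated), via ortho-quinone methide 20 (not isolated)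
Conditions: PhMe, 110 °C, slow addition of 9 (1.5 equiv) to 18, Ar
Reagents that add atoms: none
Why: Heating 9 should trigger conrotatory 4π ring opening in which the C4 methoxy group rotates outward and the allenyl group inward, giving the (Z)-dienylketene 19, whose ketene carbon and central allene carbon then join in a thermal 6π electrocyclisation (C8a–C4a) that closes ring A as ortho-quinone methide 20 with the future C4 as exocyclic methylene. Quinone methide 20 (O1=C8a–C4a=C4) is trapped by the E-silyl enol ether 18 in an inverse-electron-demand hetero-Diels–Alder reaction that forms C4–C3 and O1–C2, closes ring C by [4+2] cycloaddition and rearomatises ring A. The closest known reaction type is the thermal ring expansion of 4-allenyl-4-alkoxycyclobutenones to ortho-quinone methides with in situ capture by enol ethers. C2 and C3 arise trans because the E-alkene adds suprafacially, and C3 is set relative to Cα by the allylic stereocentre, which is expected to react through the inside-alkoxy arrangement (Cα–OSi near the alkene plane, aryl anti to the incoming methide carbon), giving the (2R,3R) adduct from (S)-18. The step needs regiocontrol, secured by the polarity match of the nucleophilic enol ether β-carbon with the methide carbon, and π-facial control, which rests only on the Cα substituents and is the weak point; slow addition of 9 keeps the quinone methide dilute relative to 18 so that self-cycloaddition is suppressed.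

Step 11
Reactants: 21 the chromane cycloadduct
Product: 22 (2R,3R)-5,7-bis(benzyloxy)-3-{(S)-[4-(benzyloxy)phenyl][(tert-butyldimethylsilyl)oxy]methyl}-2-[(tert-butyldimethylsilyl)oxy]-6-methoxy-8-methylchroman-4-ol (C4 epimers)
Conditions: DDQ, CH2Cl2/pH 7 buffer, 0 °C to rt
Reagents that add atoms: water, O
Why: DDQ should abstract hydride from C4–H, the only benzylic position activated by three ring oxygens (ortho at C5 and C8a, para at C7), and water captures the resulting cation (benzylic oxidation as practised on electron-rich flavans); the C4 configuration is inconsequential.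

Step 12
Reactants: 22 the chroman-4-ol
Product: 23 (2R,3R)-5,7-bis(benzyloxy)-3-{(S)-[4-(benzyloxy)phenyl][(tert-butyldimethylsilyl)oxy]methyl}-2-[(tert-butyldimethylsilyl)oxy]-6-methoxy-8-methylchroman-4-one
Conditions: Pr4N[RuO4] (5 mol%), N-methylmorpholine N-oxide, 4 Å MS, CH2Cl2, rt
Reagents that add atoms: none
Why: Ley–Griffith oxidation of the secondary benzylic alcohol under neutral conditions should leave the silyl acetal, the silyl ether, the benzyl ethers and the now enolisable C3–H untouched.

Step 13
Reactants: 23 the chroman-4-one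
Product: 24 (2S,3R)-5,7-bis(benzyloxy)-3-{(S)-[4-(benzyloxy)phenyl](hydroxy)methyl}-2-hydroxy-6-methoxy-8-methylchroman-4-one
Conditions: HF·pyridine, pyridine, THF, 0 °C
Reagents that add atoms: none
Why: Buffered acidic fluoride cleaves the anomeric and the secondary silyl ethers without base, so that retro-aldol cleavage, elimination to the chromone and enolate epimerisation at C3 are not invited, and C2 should settle as the trans lactol.

Step 14
Reactants: 24 the tribenzyl lactol
Product: 25 (2S,3R)-2,5,7-trihydroxy-3-[(S)-hydroxy(4-hydroxyphenyl)methyl]-6-methoxy-8-methylchroman-4-one (target)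
Conditions: H2 (1 atm), Pd/C, EtOAc, rt; filter, concentrate
Reagents that add atoms: none
Why: Neutral hydrogenolysis of the three aryl benzyl ethers should be faster than reduction of the aryl ketone or hydrogenolysis of the free benzylic alcohol, and the product is isolated by filtration alone.

**Compound list**
1 | squaric acid (3,4-dihydroxycyclobut-3-ene-1,2-dione) | OC1=C(O)C(=O)C1=O | starting material
2 | dibenzyl squarate | O=C1C(=O)C(OCc2ccccc2)=C1OCc1ccccc1 | intermediate
3 | 2,3-bis(benzyloxy)-4-hydroxy-4-methylcyclobut-2-en-1-one (racemic) | CC1(O)C(OCc2ccccc2)=C(OCc2ccccc2)C1=O | intermediate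
4 | 3-(benzyloxy)-4-methylcyclobut-3-ene-1,2-dione | CC1=C(OCc2ccccc2)C(=O)C1=O | intermediate
5 | benzyl propargyl ether | C#CCOCc1ccccc1 | starting material
6 | benzyloxyallene | C=C=COCc1ccccc1 | intermediate
7 | 1-(benzyloxy)-1-lithiopropa-1,2-diene (not isolated) | [Li]C(=C=C)OCc1ccccc1 | intermediate
8 | lithium 2-(benzyloxy)-1-[1-(benzyloxy)propa-1,2-dienyl]-3-methyl-4-oxocyclobut-2-en-1-olate (racemic, not isolated) | [Li]OC1(C(=C=C)OCc2ccccc2)C(OCc2ccccc2)=C(C)C1=O | intermediate
9 | 3-(benzyloxy)-4-[1-(benzyloxy)propa-1,2-dienyl]-4-methoxy-2-methylcyclobut-2-en-1-one (racemic) | O=C1C(C)=C(OCc2ccccc2)C1(OC)C(OCc1ccccc1)=C=C | intermediate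
10 | 1,1,3,3-tetramethoxypropane | COC(OC)CC(OC)OC | starting material
11 | sodium (E)-3-oxoprop-1-en-1-olate | [Na+].[O-]/C=C/C=O | intermediate
12 | (E)-3-[(tert-butyldimethylsilyl)oxy]prop-2-enal | CC(C)(C)[Si](C)(C)O/C=C/C=O | intermediate
13 | 1-(benzyloxy)-4-bromobenzene | Brc1ccc(OCc2ccccc2)cc1 | starting material
14 | 4-(benzyloxy)phenyllithium (not isolated) | [Li]c1ccc(OCc2ccccc2)cc1 | intermediate
15 | [4-(benzyloxy)phenyl]zinc chloride (not isolated) | Cl[Zn]c1ccc(OCc2ccccc2)cc1 | intermediate
16 | [4-(benzyloxy)phenyl](butyl)zinc (not isolated) | CCCC[Zn]c1ccc(OCc2ccccc2)cc1 | intermediate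
17 | (S,E)-1-[4-(benzyloxy)phenyl]-3-[(tert-butyldimethylsilyl)oxy]prop-2-en-1-ol | CC(C)(C)[Si](C)(C)O/C=C/[C@H](O)c1ccc(OCc2ccccc2)cc1 | intermediate
18 | (S,E)-3-[4-(benzyloxy)phenyl]-1,3-bis[(tert-butyldimethylsilyl)oxy]prop-1-ene | CC(C)(C)[Si](C)(C)O/C=C/[C@H](O[Si](C)(C)C(C)(C)C)c1ccc(OCc2ccccc2)cc1 | intermediate
19 | (3Z)-3,5-bis(benzyloxy)-4-methoxy-2-methylhepta-1,3,5,6-tetraen-1-one (dienylketene, not isolated) | O=C=C(C)/C(OCc1ccccc1)=C(\C(OCc1ccccc1)=C=C)OC | intermediate
20 | 3,5-bis(benzyloxy)-4-methoxy-2-methyl-6-methylidenecyclohexa-2,4-dien-1-one (ortho-quinone methide, not isolated) | O=C1C(C)=C(OCc2ccccc2)C(OC)=C(OCc2ccccc2)C1=C | intermediate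
21 | (2R,3R)-5,7-bis(benzyloxy)-3-{(S)-[4-(benzyloxy)phenyl][(tert-butyldimethylsilyl)oxy]methyl}-2-[(tert-butyldimethylsilyl)oxy]-6-methoxy-8-methylchromane | COc1c(OCc2ccccc2)c(C)c2c(c1OCc1ccccc1)C[C@H]([C@H](O[Si](C)(C)C(C)(C)C)c1ccc(OCc3ccccc3)cc1)[C@@H](O[Si](C)(C)C(C)(C)C)O2 | intermediate
22 | the corresponding (2R,3R)-chroman-4-ol (C4 epimers) | COc1c(OCc2ccccc2)c(C)c2c(c1OCc1ccccc1)C(O)[C@H]([C@H](O[Si](C)(C)C(C)(C)C)c1ccc(OCc3ccccc3)cc1)[C@@H](O[Si](C)(C)C(C)(C)C)O2 | intermediate
23 | the corresponding (2R,3R)-chroman-4-one | COc1c(OCc2ccccc2)c(C)c2c(c1OCc1ccccc1)C(=O)[C@H]([C@H](O[Si](C)(C)C(C)(C)C)c1ccc(OCc3ccccc3)cc1)[C@@H](O[Si](C)(C)C(C)(C)C)O2 | intermediate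
24 | (2S,3R)-5,7-bis(benzyloxy)-3-{(S)-[4-(benzyloxy)phenyl](hydroxy)methyl}-2-hydroxy-6-methoxy-8-methylchroman-4-one | COc1c(OCc2ccccc2)c(C)c2c(c1OCc1ccccc1)C(=O)[C@H]([C@H](O)c1ccc(OCc3ccccc3)cc1)[C@@H](O)O2 | intermediate
25 | (2S,3R)-2,5,7-trihydroxy-3-[(S)-hydroxy(4-hydroxyphenyl)methyl]-6-methoxy-8-methylchroman-4-one | COc1c(O)c(C)c2c(c1O)C(=O)[C@H]([C@H](O)c1ccc(O)cc1)[C@@H](O)O2 | target

**Step count and risks**

Total step count: 14. Longest linear sequence: 9 steps (steps 1–3, 5, 10–14 from squaric acid; equally steps 6–9, 10–14 from 1,1,3,3-tetramethoxypropane).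

Steps most likely to fail:

1. Step 10. The acyclic allylic stereocentre may discriminate the two enol ether faces poorly (C3 epimer), and at 110 °C the quinone methide may be lost to self-cycloaddition before it meets 18. Fallback, setting out from 9 and returning at 21: 9 is heated in toluene at 110 °C with acetic acid (5 equiv), so that quinone methide 20 is captured by conjugate addition as [2,4-bis(benzyloxy)-6-hydroxy-3-methoxy-5-methylphenyl]methyl acetate F1. This shelf-stable phenol is then treated with t-BuMgCl in toluene at −78 to 0 °C in the presence of 18; the magnesium phenoxide expels acetate, regenerates 20 at low temperature, and the cycloaddition gives 21. Ring A formation is thereby separated from the cycloaddition, which can run cold with controlled stoichiometry.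

2. Step 8. Aryl transfer to the deactivated vinylogous formate carbonyl may be slow or poorly enantioselective, and alcohol 17 may ionise and eliminate to the cinnamaldehyde on work-up. Fallback, setting out from 13 (with 9) and returning at 24:
 - Bromine–lithium exchange on 13 (n-BuLi) and formylation with DMF give 4-(benzyloxy)benzaldehyde F2.
 - Asymmetric allylboration with (−)-Ipc2B(allyl) (Et2O, −78 °C; NaOH, H2O2) gives (S)-1-[4-(benzyloxy)phenyl]but-3-en-1-ol F3.
 - Lemieux–Johnson cleavage (K2OsO4·2H2O cat., NaIO4, 2,6-lutidine, dioxane/H2O) gives (S)-3-[4-(benzyloxy)phenyl]-3-hydroxypropanal F4.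
 - t-Bu2Si(OTf)2 and Et3N in CH2Cl2 close the cyclic silyl enol ether (S)-4-[4-(benzyloxy)phenyl]-2,2-di-tert-butyl-4H-1,3,2-dioxasiline F5. Its ring fixes the enol ether geometry and holds the Cα oxygen in the alkene plane, with the aryl group shielding one face.
 - Thermolysis of 9 in the presence of F5 (toluene, 110 °C) gives the cis-fused silylene-bridged cycloadduct F6, in which C3 and Cα are configured as in 21 and C2–O and Cα–O are bridged by Si(t-Bu)2.
 - DDQ/water gives the silylene-bridged chroman-4-ol F7, and Pr4N[RuO4]/N-methylmorpholine N-oxide gives the silylene-bridged chroman-4-one F8.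
 - HF·pyridine removes the silylene and gives lactol 24, the anomeric centre equilibrating to the trans form.

3. Step 14. The benzylic Cα–OH, activated by the emerging para-hydroxyl group, may be lost by hydrogenolysis, or the lactol may dehydrate on the catalyst. Fallback, setting out from 23 and returning at 25: 23 is hydrogenolysed first (H2, Pd/C, EtOAc) while the bulky silyl ether still shields the benzylic C–O, giving (2R,3R)-2-[(tert-butyldimethylsilyl)oxy]-3-{(S)-[(tert-butyldimethylsilyl)oxy](4-hydroxyphenyl)methyl}-5,7-dihydroxy-6-methoxy-8-methylchroman-4-one F9. Both silyl groups are then removed with HF·pyridine/pyridine in THF at 0 °C to give 25.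

Further compounds
F1 | step 10 | [2,4-bis(benzyloxy)-6-hydroxy-3-methoxy-5-methylphenyl]methyl acetate | CC(=O)OCc1c(O)c(C)c(OCc2ccccc2)c(OC)c1OCc1ccccc1
F2 | step 8 | 4-(benzyloxy)benzaldehyde | O=Cc1ccc(OCc2ccccc2)cc1
F3 | step 8 | (S)-1-[4-(benzyloxy)phenyl]but-3-en-1-ol | C=CC[C@H](O)c1ccc(OCc2ccccc2)cc1
F4 | step 8 | (S)-3-[4-(benzyloxy)phenyl]-3-hydroxypropanal | O=CC[C@H](O)c1ccc(OCc2ccccc2)cc1
F5 | step 8 | (S)-4-[4-(benzyloxy)phenyl]-2,2-di-tert-butyl-4H-1,3,2-dioxasiline | CC(C)(C)[Si]1(C(C)(C)C)OC=C[C@@H](c2ccc(OCc3ccccc3)cc2)O1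
F6 | step 8 | cis-fused silylene-bridged cycloadduct (5,7-bis(benzyloxy)-6-methoxy-8-methylchromane with C2–O and Cα–O bridged by Si(t-Bu)2; 2,3-cis; C3 and Cα as in 21) | COc1c(OCc2ccccc2)c(C)c2c(c1OCc1ccccc1)C[C@@H]1[C@@H](c3ccc(OCc4ccccc4)cc3)O[Si](C(C)(C)C)(C(C)(C)C)O[C@@H]1O2
F7 | step 8 | silylene-bridged chroman-4-ol (C4 epimers) | COc1c(OCc2ccccc2)c(C)c2c(c1OCc1ccccc1)C(O)[C@@H]1[C@@H](c3ccc(OCc4ccccc4)cc3)O[Si](C(C)(C)C)(C(C)(C)C)O[C@@H]1O2
F8 | step 8 | silylene-bridged chroman-4-one | COc1c(OCc2ccccc2)c(C)c2c(c1OCc1ccccc1)C(=O)[C@@H]1[C@@H](c3ccc(OCc4ccccc4)cc3)O[Si](C(C)(C)C)(C(C)(C)C)O[C@@H]1O2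
F9 | step 14 | (2R,3R)-2-[(tert-butyldimethylsilyl)oxy]-3-{(S)-[(tert-butyldimethylsilyl)oxy](4-hydroxyphenyl)methyl}-5,7-dihydroxy-6-methoxy-8-methylchroman-4-one | COc1c(O)c(C)c2c(c1O)C(=O)[C@H]([C@H](O[Si](C)(C)C(C)(C)C)c1ccc(O)cc1)[C@@H](O[Si](C)(C)C(C)(C)C)O2
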